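**Plan**
Numbering: C1/C5 ring fusion, C2, C3=C4(Me), C6(OH), C7, C8, C9(OH), C10(=CH2); side chain C11(Me), C12(OAc), C13(OAc), C14=C15Me2.
Feature: C1 and C5 are neighbouring trans stereocentres of the five-membered ring (C1–C5), and each carries one arm of the seven-membered ring (C10 on C1, C6 on C5); this is the pattern left by 1,4-addition to cyclopentenone and capture of the enolate.
Cuts: C8–C9 (seven-membered ring) first, then C4–CH3, then C1–C10 and C5–C6 together, leaving cyclopentenone, a 2-metallated acrolein acetal (C9, C10, =CH2) and the aldehyde C6–C8/C11–C15.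
Forward: the aldehyde is built through a δ-lactone (alkoxyallylboration of prenal, acrylate metathesis, methyl cuprate, enolate alkylation); the three pieces are joined on the preformed five-membered ring; C4 is methylated; the seven-membered ring is closed last at C8–C9; the MOM groups are exchanged for acetates.
Stereochemistry: C12/C13 from the Ipc2B reagent; C11 and C7 from trans additions on the lactone; C1 from the chiral copper ligand; C5 trans to C1; C6 from a chair aldol transition state with Felkin–Anh control; C9 from the ring-closure transition state.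

Key step: step 14

Remark: C1 is fixed by the phosphoramidite of step 14; the (R,S,S) antipode is written because, by topological analogy with dialkylzinc additions, it should give (R)-C1, and the sense is to be confirmed on 21 alone before the aldehyde is committed.

**Route**

Step 1
Reactants: 1 prop-2-en-1-ol
Product: 2 3-(methoxymethoxy)prop-1-ene
Conditions: MOMCl, i-Pr2NEt, CH2Cl2, 0 °C → rt
Reagents that add atoms: chloromethyl methyl ether, COCCl
Why: Williamson-type O-alkylation of the alcohol by the chloromethyl ether under amine base (MOM protection); no stereocentre is involved.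

Step 2
Reactants: 2 3-(methoxymethoxy)prop-1-ene; 3 3-methylbut-2-enal
Product: 6 (3S,4S)-3-(methoxymethoxy)-6-methylhepta-1,5-dien-4-ol, via lithiated allyl ether 4 (not isolated), via alkoxyallylborane 5 (not isolated)
Conditions: s-BuLi, THF, −78 °C; (+)-Ipc2BOMe, −78 °C; BF3·OEt2; 3, −78 °C; then NaOH, H2O2, 0 °C → rt
Reagents that add atoms: none
Why: Brown alkoxyallylboration: the chelated (Z)-alkoxyallyl anion gives a (Z)-allylborane that adds 1,2 to the enal through a chair transition state, so the (Z) geometry should give the syn diol monoether and the Ipc groups derived from (−)-α-pinene should direct attack to the Re face, setting C12 and C13 as (S,S).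

Step 3
Reactants: 6 (3S,4S)-3-(methoxymethoxy)-6-methylhepta-1,5-dien-4-ol
Product: 7 (3S,4S)-3-(methoxymethoxy)-6-methylhepta-1,5-dien-4-yl prop-2-enoate
Conditions: acryloyl chloride, Et3N, CH2Cl2, −78 → 0 °C
Reagents that add atoms: acryloyl chloride, C=CC(=O)Cl
Why: O-acylation of the secondary allylic alcohol by the acid chloride; the stereocentres are untouched.

Step 4
Reactants: 7 (3S,4S)-3-(methoxymethoxy)-6-methylhepta-1,5-dien-4-yl prop-2-enoate
Product: 8 (5S,6S)-5-(methoxymethoxy)-6-(2-methylprop-1-en-1-yl)-5,6-dihydro-2H-pyran-2-one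
Conditions: second-generation Grubbs catalyst RuCl2(=CHPh)(PCy3)(H2IMes) (5 mol%), CH2Cl2 (0.005 M), 40 °C
Reagents that add atoms: none
Why: Ring-closing metathesis: the carbene should load on the monosubstituted vinyl group and close onto the acrylate to the six-membered lactone, while the trisubstituted isobutenyl group is too hindered to compete.

Step 5
Reactants: 8 (5S,6S)-5-(methoxymethoxy)-6-(2-methylprop-1-en-1-yl)-5,6-dihydro-2H-pyran-2-one
Product: 9 (4R,5S,6S)-5-(methoxymethoxy)-4-methyl-6-(2-methylprop-1-en-1-yl)oxan-2-one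
Conditions: Me2CuLi (from MeLi, CuI), Et2O, −78 → −30 °C; aq. NH4Cl
Reagents that add atoms: lithium dimethylcuprate, [Li+].C[Cu-]C
Why: Gilman 1,4-addition to the unsaturated lactone; the methyl group should enter anti to the C12 alkoxy group and to the cis C13 substituent, which sets C11 (4,5-trans).

Step 6
Reactants: 10 (4-methoxyphenyl)methanol
Product: 11 1-methoxy-4-{[(methylsulfanyl)methoxy]methyl}benzene
Conditions: NaH, ClCH2SMe, NaI (cat.), THF, 0 °C → rt
Reagents that add atoms: chloromethyl methyl sulfide, CSCCl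
Why: Williamson alkylation of the sodium alkoxide gives the methylthiomethyl ether.

Step 7
Reactants: 11 1-methoxy-4-{[(methylsulfanyl)methoxy]methyl}benzene
Product: 12 1-[(chloromethoxy)methyl]-4-methoxybenzene
Conditions: SO2Cl2, CH2Cl2, −78 °C; volatiles removed, used crude
Reagents that add atoms: sulfuryl chloride, O=S(=O)(Cl)Cl
Why: Chlorinolysis of the O,S-acetal by sulfuryl chloride gives the chloromethyl ether without acid that would cleave the PMB group.

Step 8
Reactants: 9 (4R,5S,6S)-5-(methoxymethoxy)-4-methyl-6-(2-methylprop-1-en-1-yl)oxan-2-one; 12 1-[(chloromethoxy)methyl]-4-methoxybenzene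
Product: 14 (3S,4R,5S,6S)-3-{[(4-methoxybenzyl)oxy]methyl}-5-(methoxymethoxy)-4-methyl-6-(2-methylprop-1-en-1-yl)oxan-2-one, via lithium enolate 13 (not isolated)
Conditions: LiN(i-Pr)2, THF, −78 °C; then 12, −78 → −30 °C
Reagents that add atoms: none
Why: Lactone enolate alkylation with a reactive alkoxymethyl chloride; the electrophile should approach anti to the adjacent C11 methyl group, and the 3,4-trans product with all three substituents C3–C5 equatorial is also the thermodynamic one, which sets C7.

Step 9
Reactants: 14 (3S,4R,5S,6S)-3-{[(4-methoxybenzyl)oxy]methyl}-5-(methoxymethoxy)-4-methyl-6-(2-methylprop-1-en-1-yl)oxan-2-one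
Product: 15 (2R,3R,4S,5S)-2-{[(4-methoxybenzyl)oxy]methyl}-4-(methoxymethoxy)-3,7-dimethyloct-6-ene-1,5-diol
Conditions: LiAlH4, THF, 0 °C
Reagents that add atoms: none
Why: Hydride reduction of the lactone to the diol (the carbonyl carbon becomes C8); ethers and the alkene are inert.

Step 10
Reactants: 15 (2R,3R,4S,5S)-2-{[(4-methoxybenzyl)oxy]methyl}-4-(methoxymethoxy)-3,7-dimethyloct-6-ene-1,5-diol
Product: 16 the C8 (primary) tert-butyldimethylsilyl ether of 15
Conditions: TBSCl (1.05 equiv), imidazole, CH2Cl2, 0 °C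
Reagents that add atoms: tert-butyldimethylsilyl chloride, CC(C)(C)[Si](C)(C)Cl
Why: Sterically controlled silylation of the primary hydroxyl in the presence of the secondary allylic one.

Step 11
Reactants: 16 the C8 (primary) tert-butyldimethylsilyl ether of 15
Product: 17 the C13 methoxymethyl ether of 16
Conditions: MOMCl, i-Pr2NEt, n-Bu4NI (cat.), CH2Cl2, 0 → 35 °C
Reagents that add atoms: chloromethyl methyl ether, COCCl
Why: MOM protection of the remaining secondary alcohol, so that C12 and C13 carry the same acetal group.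

Step 12
Reactants: 17 the C13 methoxymethyl ether of 16
Product: 18 the C6 primary alcohol (17 without the 4-methoxybenzyl group)
Conditions: DDQ, CH2Cl2/pH 7 buffer, 0 °C
Reagents that add atoms: none
Why: Oxidative PMB cleavage through the benzylic oxocarbenium ion; silyl and MOM ethers and the trisubstituted alkene should survive.

Step 13
Reactants: 18 the C6 primary alcohol (17 without the 4-methoxybenzyl group)
Product: 19 (2R,3R,4S,5S)-2-{[(tert-butyldimethylsilyl)oxy]methyl}-4,5-bis(methoxymethoxy)-3,7-dimethyloct-6-enal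
Conditions: Dess–Martin periodinane, NaHCO3, CH2Cl2, 0 °C → rt; used at once
Reagents that add atoms: none
Why: Dess–Martin oxidation under buffered conditions that should not epimerise the α-stereocentre C7.

Step 14
Reactants: 20 2-bromo-3,3-diethoxyprop-1-ene; 21 cyclopent-2-en-1-one; 19 (2R,3R,4S,5S)-2-{[(tert-butyldimethylsilyl)oxy]methyl}-4,5-bis(methoxymethoxy)-3,7-dimethyloct-6-enal
Product: 25 (2R,3R)-3-(3,3-diethoxyprop-1-en-2-yl)-2-[(1R,2R,3R,4S,5S)-2-{[(tert-butyldimethylsilyl)oxy]methyl}-1-hydroxy-4,5-bis(methoxymethoxy)-3,7-dimethyloct-6-en-1-yl]cyclopentan-1-one, via alkenyllithium 22 (not isolated), via alkenylalane 23 (not isolated), via aluminium enolate 24 (not isolated)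
Conditions: 20, t-BuLi (2 equiv), Et2O, −78 °C; Me2AlCl, −78 → −30 °C; 21, copper thiophene-2-carboxylate CuO2CC4H3S (5 mol%), (R,S,S)-BINOL bis(1-phenylethyl)amine phosphoramidite (10 mol%), Et2O, −30 °C; then 19, −78 °C; aq. potassium sodium tartrate
Reagents that add atoms: none
Why: Bromine–lithium exchange gives alkenyllithium 22, which is transmetalated to the dimethylalkenylalane 23; the chiral copper–phosphoramidite complex transfers the alkenyl group to the β-carbon of cyclopentenone (C1), and the dimethylaluminium enolate 24 is intercepted by aldehyde 19 through a closed six-membered Zimmerman–Traxler transition state. The closest known reaction type is the copper-catalysed asymmetric conjugate addition of alkenylaluminium reagents to cyclic enones with aldol capture of the metal enolate (three-component coupling on cyclopentenone). No ring is closed; the bonds C1–C10 and C5–C6 are formed. C1 is set by the ligand; C5 is set by the substrate, because the aldehyde meets the enolate on the face anti to the new C1 substituent (2,3-trans); C6 follows from the chair transition state of the ring-fixed E(O)-enolate (anti aldol) together with Felkin–Anh approach past the C7 hydrogen with the C11 branch as the large group, a pairing that is matched for an E-enolate and (R)-C1. The step needs 1,4- over 1,2-addition (copper catalysis), alkenyl over methyl transfer (the sp2 group migrates preferentially) and a non-chelated aldehyde (the C8 oxygen carries a bulky silyl group), while the diethyl acetal keeps C9 inert.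

Step 15
Reactants: 25 the trans aldol of step 14
Product: 26 the C6 tert-butyldimethylsilyl ether of 25
Conditions: TBSOTf, 2,6-lutidine, CH2Cl2, −78 °C
Reagents that add atoms: tert-butyldimethylsilyl triflate, CC(C)(C)[Si](C)(C)OS(=O)(=O)C(F)(F)F
Why: Silylation of the hindered β-hydroxy ketone by the silyl triflate at a temperature where the acetal and MOM groups should not be attacked; it blocks retro-aldol cleavage in the next step.

Step 16
Reactants: 26 the C6 tert-butyldimethylsilyl ether of 25
Product: 28 the C3=C4 enol triflate of 26, via potassium enolate 27 (not isolated)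
Conditions: KN(SiMe3)2, THF, −78 °C; PhNTf2, −78 → 0 °C
Reagents that add atoms: N-phenylbis(trifluoromethanesulfonimide), O=S(=O)(N(c1ccccc1)S(=O)(=O)C(F)(F)F)C(F)(F)F
Why: Kinetic deprotonation at the unhindered C3 methylene (not at the substituted C5 methine) and O-triflation of the enolate give the regiodefined enol triflate.

Step 17
Reactants: 28 the C3=C4 enol triflate of 26
Product: 29 the C4-methyl cyclopentene (C3=C4) with the diethyl acetal and both silyl ethers in place
Conditions: MeMgBr, Fe(acac)3 (5 mol%), THF/NMP, −30 °C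
Reagents that add atoms: methylmagnesium bromide, C[Mg]Br
Why: Iron-catalysed Kumada-type cross-coupling of the alkenyl triflate with the methyl Grignard reagent installs the C4 methyl group with the double bond already in place.

Step 18
Reactants: 29 the C4-methyl cyclopentene (C3=C4) with the diethyl acetal and both silyl ethers in place
Product: 30 the C8 primary alcohol (C6 silyl ether retained)
Conditions: HF·pyridine, pyridine, THF, 0 °C
Reagents that add atoms: none
Why: Buffered fluoride desilylation removes the primary silyl ether much faster than the hindered secondary one, and the buffer should protect the acetal.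

Step 19
Reactants: 30 the C8 primary alcohol (C6 silyl ether retained)
Product: 31 the C8 primary iodide
Conditions: I2, PPh3, imidazole, CH2Cl2, 0 °C
Reagents that add atoms: iodine, II
Why: Appel-type iodination (SN2 displacement of the oxyphosphonium at the primary carbon) under imidazole buffering.

Step 20
Reactants: 31 the C8 primary iodide
Product: 32 the 2-substituted acrolein (C9 aldehyde) carrying the C8 iodide
Conditions: PPTS (cat.), acetone/H2O, rt; used at once
Reagents that add atoms: water, O
Why: Mild acid hydrolysis of the allylic diethyl acetal through the conjugated oxocarbenium ion; MOM ethers, the silyl ether and the iodide should be stable.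

Step 21
Reactants: 32 the 2-substituted acrolein (C9 aldehyde) carrying the C8 iodide
Product: 34 the trans-fused bicyclic allylic alcohol (C9–OH, C6–OTBS, C12/C13 MOM ethers), via alkyllithium 33 (not isolated)
Conditions: t-BuLi (2.05 equiv), Et2O/pentane, −100 °C, high dilution; aq. NH4Cl
Reagents that add atoms: none
Why: Iodine–lithium exchange at the primary iodide should outrun carbonyl addition of t-BuLi at −100 °C, and the C8 carbanion then adds 1,2 to the C9 aldehyde (halogen–metal exchange-initiated anionic cyclisation, 7-exo-trig) before silyl migration from the C6 oxygen can occur; the lithium alkoxide is expected pseudo-equatorial and trans to the C7 side chain, giving (R)-C9.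

Step 22
Reactants: 34 the trans-fused bicyclic allylic alcohol (C9–OH, C6–OTBS, C12/C13 MOM ethers)
Product: 35 the C6,C9-bis(tert-butyldimethylsilyl) ether
Conditions: TBSOTf, 2,6-lutidine, CH2Cl2, −78 °C
Reagents that add atoms: tert-butyldimethylsilyl triflate, CC(C)(C)[Si](C)(C)OS(=O)(=O)C(F)(F)F
Why: Silylation of the allylic alcohol, so that only C12 and C13 carry free hydroxyls after the next step.

Step 23
Reactants: 35 the C6,C9-bis(tert-butyldimethylsilyl) ether
Product: 36 the C12,C13-diol (both silyl ethers retained)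
Conditions: Me2BBr, CH2Cl2, −78 °C; then THF, aq. NaHCO3
Reagents that add atoms: none
Why: The bromoborane should cleave both MOM acetals through bromomethyl ethers at −78 °C, conditions under which tert-butyldimethylsilyl ethers are normally retained and no Brønsted acid reaches the allylic C13–O bond.

Step 24
Reactants: 36 the C12,C13-diol (both silyl ethers retained)
Product: 37 the C12,C13-diacetate
Conditions: Ac2O, pyridine, DMAP (cat.), CH2Cl2, rt
Reagents that add atoms: acetic anhydride, CC(=O)OC(C)=O
Why: Nucleophile-catalysed acylation of the two secondary alcohols; C6 and C9 are masked.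

Step 25
Reactants: 37 the C12,C13-diacetate
Product: 38 CNP0423623.2, (2R,3S,4S)-2-[(3aS,4R,5S,7R,8aR)-4,7-dihydroxy-3-methyl-8-methylidene-1,3a,4,5,6,7,8,8a-octahydroazulen-5-yl]-6-methylhept-5-ene-3,4-diyl diacetate
Conditions: HF·pyridine, THF, 0 °C → rt
Reagents that add atoms: none
Why: Fluoride desilylation under mildly acidic conditions frees C6–OH and C9–OH without the acetate migration that basic fluoride could cause.

**Compound list**

1 | prop-2-en-1-ol | C=CCO | starting material
2 | 3-(methoxymethoxy)prop-1-ene | C=CCOCOC | intermediate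
3 | 3-methylbut-2-enal | CC(C)=CC=O | starting material
4 | [(Z)-3-(methoxymethoxy)prop-2-en-1-yl]lithium | [Li]C/C=C\OCOC | intermediate
5 | [(Z)-3-(methoxymethoxy)prop-2-en-1-yl]diisopinocampheylborane, Ipc groups from (−)-α-pinene | COCO/C=C\CB([C@H]1C[C@H]2C[C@H](C2(C)C)[C@@H]1C)[C@H]1C[C@H]2C[C@H](C2(C)C)[C@@H]1C | intermediate
6 | (3S,4S)-3-(methoxymethoxy)-6-methylhepta-1,5-dien-4-ol | C=C[C@H](OCOC)[C@@H](O)C=C(C)C | intermediate
7 | (3S,4S)-3-(methoxymethoxy)-6-methylhepta-1,5-dien-4-yl prop-2-enoate | C=CC(=O)O[C@@H](C=C(C)C)[C@@H](OCOC)C=C | intermediate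
8 | (5S,6S)-5-(methoxymethoxy)-6-(2-methylprop-1-en-1-yl)-5,6-dihydro-2H-pyran-2-one | O=C1C=C[C@H](OCOC)[C@H](C=C(C)C)O1 | intermediate
9 | (4R,5S,6S)-5-(methoxymethoxy)-4-methyl-6-(2-methylprop-1-en-1-yl)oxan-2-one | O=C1C[C@@H](C)[C@H](OCOC)[C@H](C=C(C)C)O1 | intermediate
10 | (4-methoxyphenyl)methanol | COc1ccc(CO)cc1 | starting material
11 | 1-methoxy-4-{[(methylsulfanyl)methoxy]methyl}benzene | COc1ccc(COCSC)cc1 | intermediate
12 | 1-[(chloromethoxy)methyl]-4-methoxybenzene | COc1ccc(COCCl)cc1 | intermediate
13 | lithium enolate of lactone 9 | [Li]OC1=C[C@@H](C)[C@H](OCOC)[C@H](C=C(C)C)O1 | intermediate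
14 | (3S,4R,5S,6S)-3-{[(4-methoxybenzyl)oxy]methyl}-5-(methoxymethoxy)-4-methyl-6-(2-methylprop-1-en-1-yl)oxan-2-one | O=C1[C@H](COCc2ccc(OC)cc2)[C@@H](C)[C@H](OCOC)[C@H](C=C(C)C)O1 | intermediate
15 | (2R,3R,4S,5S)-2-{[(4-methoxybenzyl)oxy]methyl}-4-(methoxymethoxy)-3,7-dimethyloct-6-ene-1,5-diol | OC[C@H](COCc1ccc(OC)cc1)[C@@H](C)[C@H](OCOC)[C@@H](O)C=C(C)C | intermediate
16 | 15 with the primary (C8) hydroxyl as tert-butyldimethylsilyl ether | CC(C)(C)[Si](C)(C)OC[C@H](COCc1ccc(OC)cc1)[C@@H](C)[C@H](OCOC)[C@@H](O)C=C(C)C | intermediate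
17 | 16 with the C13 hydroxyl as methoxymethyl ether | CC(C)(C)[Si](C)(C)OC[C@H](COCc1ccc(OC)cc1)[C@@H](C)[C@H](OCOC)[C@@H](OCOC)C=C(C)C | intermediate
18 | 17 with the C6 hydroxyl free (4-methoxybenzyl removed) | CC(C)(C)[Si](C)(C)OC[C@H](CO)[C@@H](C)[C@H](OCOC)[C@@H](OCOC)C=C(C)C | intermediate
19 | (2R,3R,4S,5S)-2-{[(tert-butyldimethylsilyl)oxy]methyl}-4,5-bis(methoxymethoxy)-3,7-dimethyloct-6-enal | CC(C)(C)[Si](C)(C)OC[C@H](C=O)[C@@H](C)[C@H](OCOC)[C@@H](OCOC)C=C(C)C | intermediate
20 | 2-bromo-3,3-diethoxyprop-1-ene | C=C(Br)C(OCC)OCC | starting material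
21 | cyclopent-2-en-1-one | O=C1C=CCC1 | starting material
22 | (3,3-diethoxyprop-1-en-2-yl)lithium | [Li]C(=C)C(OCC)OCC | intermediate
23 | (3,3-diethoxyprop-1-en-2-yl)dimethylalane | C[Al](C)C(=C)C(OCC)OCC | intermediate
24 | dimethylaluminium (R)-3-(3,3-diethoxyprop-1-en-2-yl)cyclopent-1-en-1-olate | C=C(C(OCC)OCC)[C@@H]1CCC(O[Al](C)C)=C1 | intermediate
25 | (2R,3R)-3-(3,3-diethoxyprop-1-en-2-yl)-2-[(1R,2R,3R,4S,5S)-2-{[(tert-butyldimethylsilyl)oxy]methyl}-1-hydroxy-4,5-bis(methoxymethoxy)-3,7-dimethyloct-6-en-1-yl]cyclopentan-1-one | C=C(C(OCC)OCC)[C@@H]1CCC(=O)[C@H]1[C@H](O)[C@@H](CO[Si](C)(C)C(C)(C)C)[C@@H](C)[C@H](OCOC)[C@@H](OCOC)C=C(C)C | intermediate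
26 | 25 with the C6 hydroxyl as tert-butyldimethylsilyl ether | C=C(C(OCC)OCC)[C@@H]1CCC(=O)[C@H]1[C@H](O[Si](C)(C)C(C)(C)C)[C@@H](CO[Si](C)(C)C(C)(C)C)[C@@H](C)[C@H](OCOC)[C@@H](OCOC)C=C(C)C | intermediate
27 | potassium C3=C4 enolate of 26 | C=C(C(OCC)OCC)[C@@H]1CC=C(O[K])[C@H]1[C@H](O[Si](C)(C)C(C)(C)C)[C@@H](CO[Si](C)(C)C(C)(C)C)[C@@H](C)[C@H](OCOC)[C@@H](OCOC)C=C(C)C | intermediate
28 | C3=C4 enol triflate of 26 | C=C(C(OCC)OCC)[C@@H]1CC=C(OS(=O)(=O)C(F)(F)F)[C@H]1[C@H](O[Si](C)(C)C(C)(C)C)[C@@H](CO[Si](C)(C)C(C)(C)C)[C@@H](C)[C@H](OCOC)[C@@H](OCOC)C=C(C)C | intermediate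
29 | C4-methyl cyclopentene (C3=C4) with diethyl acetal, C6 and C8 silyl ethers, C12/C13 MOM ethers | C=C(C(OCC)OCC)[C@@H]1CC=C(C)[C@H]1[C@H](O[Si](C)(C)C(C)(C)C)[C@@H](CO[Si](C)(C)C(C)(C)C)[C@@H](C)[C@H](OCOC)[C@@H](OCOC)C=C(C)C | intermediate
30 | 29 with the C8 hydroxyl free | C=C(C(OCC)OCC)[C@@H]1CC=C(C)[C@H]1[C@H](O[Si](C)(C)C(C)(C)C)[C@@H](CO)[C@@H](C)[C@H](OCOC)[C@@H](OCOC)C=C(C)C | intermediate
31 | C8 primary iodide from 30 | C=C(C(OCC)OCC)[C@@H]1CC=C(C)[C@H]1[C@H](O[Si](C)(C)C(C)(C)C)[C@@H](CI)[C@@H](C)[C@H](OCOC)[C@@H](OCOC)C=C(C)C | intermediate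
32 | 2-substituted acrolein (C9 aldehyde, C10=CH2) with the C8 iodide | C=C(C=O)[C@@H]1CC=C(C)[C@H]1[C@H](O[Si](C)(C)C(C)(C)C)[C@@H](CI)[C@@H](C)[C@H](OCOC)[C@@H](OCOC)C=C(C)C | intermediate
33 | C8 alkyllithium from 32 | C=C(C=O)[C@@H]1CC=C(C)[C@H]1[C@H](O[Si](C)(C)C(C)(C)C)[C@@H](C[Li])[C@@H](C)[C@H](OCOC)[C@@H](OCOC)C=C(C)C | intermediate
34 | trans-fused octahydroazulene with C9–OH (R), C6–OTBS, C10=CH2, C3=C4(Me), C12/C13 MOM ethers | C=C1[C@H](O)C[C@@H]([C@@H](C)[C@H](OCOC)[C@@H](OCOC)C=C(C)C)[C@@H](O[Si](C)(C)C(C)(C)C)[C@@H]2C(C)=CC[C@@H]12 | intermediate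
35 | 34 with the C9 hydroxyl as tert-butyldimethylsilyl ether | C=C1[C@H](O[Si](C)(C)C(C)(C)C)C[C@@H]([C@@H](C)[C@H](OCOC)[C@@H](OCOC)C=C(C)C)[C@@H](O[Si](C)(C)C(C)(C)C)[C@@H]2C(C)=CC[C@@H]12 | intermediate
36 | 35 with C12–OH and C13–OH free | C=C1[C@H](O[Si](C)(C)C(C)(C)C)C[C@@H]([C@@H](C)[C@H](O)[C@@H](O)C=C(C)C)[C@@H](O[Si](C)(C)C(C)(C)C)[C@@H]2C(C)=CC[C@@H]12 | intermediate
37 | C12,C13-diacetate of 36 | C=C1[C@H](O[Si](C)(C)C(C)(C)C)C[C@@H]([C@@H](C)[C@H](OC(C)=O)[C@@H](OC(C)=O)C=C(C)C)[C@@H](O[Si](C)(C)C(C)(C)C)[C@@H]2C(C)=CC[C@@H]12 | intermediate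
38 | CNP0423623.2, (2R,3S,4S)-2-[(3aS,4R,5S,7R,8aR)-4,7-dihydroxy-3-methyl-8-methylidene-1,3a,4,5,6,7,8,8a-octahydroazulen-5-yl]-6-methylhept-5-ene-3,4-diyl diacetate | C=C1[C@H](O)C[C@@H]([C@@H](C)[C@H](OC(C)=O)[C@H](C=C(C)C)OC(C)=O)[C@@H](O)[C@@H]2C(C)=CC[C@@H]12 | target

**Step count and risks**

Total step count: 25. Longest linear sequence: 23 steps (1–5, then 8–25); steps 6 and 7 make the alkylating agent 12 on a side branch.

Steps most likely to fail:

1. Step 14. Capture of the aluminium enolate by the α-branched aldehyde may be slow, so that proton transfer between enolate and aldolate, epimerisation at C7 or Lewis-acid opening of the acetal lowers yield and the C5/C6 selectivity. Fallback: the two events are separated. Setting out from 20 and 21, the conjugate addition is run as in step 14 and enolate 24 is silylated with TMSOTf to the regiodefined trimethylsilyl enol ether F1, which is isolated. MeLi (THF, 0 °C) regenerates the lithium enolate, ZnCl2 converts it into the zinc enolate, and addition of 19 at −78 °C should give the same trans aldol through a closed transition state; the route is rejoined at 25.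

2. Step 21. Direct addition of t-BuLi to the enal or deprotonation at C1 may compete with the exchange and ring closure, and the closure may deliver the alkoxide mainly on the wrong face of C9. Fallback: the electrophile is changed to an amide and C9 is set by reduction. Setting out from 32, Pinnick oxidation (NaClO2, NaH2PO4, 2-methylbut-2-ene) gives carboxylic acid F2, and coupling with MeNH(OMe)·HCl (EDC, i-Pr2NEt) gives Weinreb amide F3. Iodine–lithium exchange (t-BuLi, −100 °C) then closes the ring through the chelated tetrahedral intermediate, which releases the exo-methylene ketone F4 only on work-up. Luche reduction (NaBH4, CeCl3·7H2O, MeOH, −78 °C) with axial hydride delivery should give the equatorial alcohol, and the route is rejoined at 34. A C9 epimer formed in step 21 can be brought to the same ketone with Dess–Martin periodinane.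

3. Step 23. The Lewis acid may also remove or shift the allylic silyl ether at C9 while the acetals are cleaved. Fallback: C9 is carried through the exchange as the ketone, which needs no protection. Setting out from 34, Dess–Martin oxidation gives exo-methylene ketone F4 (the compound also met in the fallback to step 21). Me2BBr then frees keto diol F5, acetylation gives keto diacetate F6, Luche reduction, which leaves acetates untouched, gives mono-silyl ether diacetate F7, and HF·pyridine removes the C6 silyl group; the route is rejoined at the target 38.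

**Further compounds**

F1 | step 14 | {[(R)-3-(3,3-diethoxyprop-1-en-2-yl)cyclopent-1-en-1-yl]oxy}trimethylsilane | C=C(C(OCC)OCC)[C@@H]1CCC(O[Si](C)(C)C)=C1
F2 | step 21 | acrylic acid from 32 (C9 carboxylic acid, C8 iodide) | C=C(C(=O)O)[C@@H]1CC=C(C)[C@H]1[C@H](O[Si](C)(C)C(C)(C)C)[C@@H](CI)[C@@H](C)[C@H](OCOC)[C@@H](OCOC)C=C(C)C
F3 | step 21 | N-methoxy-N-methyl amide of F2 | C=C(C(=O)N(C)OC)[C@@H]1CC=C(C)[C@H]1[C@H](O[Si](C)(C)C(C)(C)C)[C@@H](CI)[C@@H](C)[C@H](OCOC)[C@@H](OCOC)C=C(C)C
F4 | step 21 | C9 ketone corresponding to 34 (exo-methylene ketone) | C=C1C(=O)C[C@@H]([C@@H](C)[C@H](OCOC)[C@@H](OCOC)C=C(C)C)[C@@H](O[Si](C)(C)C(C)(C)C)[C@@H]2C(C)=CC[C@@H]12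
F5 | step 23 | C9 ketone with C12–OH and C13–OH free | C=C1C(=O)C[C@@H]([C@@H](C)[C@H](O)[C@@H](O)C=C(C)C)[C@@H](O[Si](C)(C)C(C)(C)C)[C@@H]2C(C)=CC[C@@H]12
F6 | step 23 | C9 ketone C12,C13-diacetate | C=C1C(=O)C[C@@H]([C@@H](C)[C@H](OC(C)=O)[C@@H](OC(C)=O)C=C(C)C)[C@@H](O[Si](C)(C)C(C)(C)C)[C@@H]2C(C)=CC[C@@H]12
F7 | step 23 | C9 alcohol C12,C13-diacetate with the C6 silyl ether | C=C1[C@H](O)C[C@@H]([C@@H](C)[C@H](OC(C)=O)[C@@H](OC(C)=O)C=C(C)C)[C@@H](O[Si](C)(C)C(C)(C)C)[C@@H]2C(C)=CC[C@@H]12
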